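Assumption: the SMILES is taken as drawn, which gives (3R,5S,9R,10R,11S,13E), an ent-labdane. Labdane numbering (C1–C20) is used for all atoms, also in the monocyclic precursors.

## Analysis of the target

- **Skeleton.** Target 20 is the 3,15-diacetate of an ent-labda-7,13E-diene-3,11,15-triol. It holds a trans-decalin (ring A: C1–C5 and C10; ring B: C5–C10).
- **Substituents.** C4 carries the geminal methyls C18/C19, C10 the angular methyl C20, and C8 the vinylic methyl C17. The double bond C7=C8 is endocyclic. C9 carries the chain C11H(OH)–C12H2–C13(C16H3)=C14H–C15H2OAc.
- **Ring stereocentres.** The C3 acetoxy group is equatorial. H5 and C20 are trans-diaxial. H9 is axial and anti to C20, so C11 is equatorial and lies on the same side of ring B as C20.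
- **C11.** This fifth stereocentre lies outside the rings, wedged between C1H2, C17 and C20. No conformational lock ties it to the decalin.
- **Sensitive groups.**
  - Two acetates must be told apart from the free, hindered 11-OH.
  - Every C11 carbonyl precursor is β,γ-unsaturated, so it can slip into conjugation or epimerise at C9.
  - The primary allylic acetate ionises easily.
- **What is hard.**
  - The quaternary C4 sits next to the oxygenated C3.
  - At C9, any C–C bond made to an sp2 C9 of a finished decalin enters axially, anti to C20, which is the wrong face.
  - C11 has no bias that can be predicted.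
  - The 13E trisubstituted alkene must be set.
- **Feature that is used.** Ring B with C17, C7=C8, H5 and the C4/C18/C19 unit on C5 is atom for atom (S)-carvone 1. C9 is its carbonyl carbon, C10 its α′-CH2, and C4(=C18H2)C19H3 its isopropenyl group. Ring A then lacks only C1–C3, C20 and one bond, C3–C4. That bond joins an oxygenated carbon to the internal carbon of a 1,1-disubstituted alkene.

## Retrosynthetic reasoning

**C15–O acyl bond (20 ⇒ 19).** The last step only tells a primary allylic alcohol from the buried 11-OH. This needs no protecting group, provided the C3 acetate is already in place. The C3 acetate must therefore enter before C11–OH exists, and everything after that must tolerate an acetate.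

**C15–O and C16–H (19 ⇒ 17).** The E-allylic alcohol is read as the 1,4-hydration product of a 2-substituted 1,3-diene, C16H2=C13–C14H=C15H2.
- A 1,4-hydroboration on the s-cis-bound diene places C16 and C15 cis on the new C13=C14 bond.
- For this substitution pattern that is the E isomer, so the geometry follows from the mechanism and not from a thermodynamic preference.
- Olefination or reduction chemistry would kill the acetate and is avoided.

**C11–C12 (17 ⇒ 11 + 12, chirality from 13).**
- The chain is cut next to the carbinol, so the whole C5 unit comes from isoprene 12 as an allylborane.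
- The bond forms at the γ-CH2 of a symmetrical 2-vinylallyl unit, so no α/γ problem arises.
- The pocket around C11 gives no reliable substrate bias. The configuration is therefore imposed by the isopinocampheyl groups of 13 through a closed chair transition state.

**C9–C11 and C9–H (11 ⇒ 10 ⇒ 9 ⇒ 8).**
- C11 is not attached to its final face of C9.
- A one-carbon sulfur ylide adds to the C9 ketone of 8 from the open axial face, anti to C20.
- The Lewis-acid rearrangement of the spiro-epoxide then moves a hydride from C11 to that same axial face and swings C11 into the equatorial site.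
- The natural axial preference, which defeats direct C–C bond formation, is thus used to deliver H9.
- The acetate enters between the two operations (9 ⇒ 10), because it would not survive the ylide.

**C3–C4 (8 ⇒ 7, key disconnection).**
- Cutting C3–C4 opens ring A and turns C4 back into an isopropenyl carbon and C3 into an aldehyde.
- Forward, a hydrogen atom is added to C18H2, and the tertiary C4 radical closes onto C3=O.
- One operation makes the second methyl on C4, the quaternary C4, ring A and the C3 carbinol.
- No other cut of ring A leaves a precursor whose remaining ring, alkene, methyl group and stereocentre can all be bought.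

**C10–C1 and C10–C20 (7 ⇒ 5 ⇒ 3 ⇒ 1).**
- The quaternary C10 comes from two successive α′-alkylations of 1.
- The order is fixed by the target: methyl first, the three-carbon arm second. The second electrophile enters anti to the isopropenyl group, which places C1 trans to C4 as a trans-decalin requires.
- The arm is brought in as an activated propargyl unit, because a quaternary centre is being made.
- The alkyne is then converted into the aldehyde by anti-Markovnikov hydration.

## Alternatives that were turned down

**Alternative 1:** the textbook biomimetic cut of C4–C5 and C9–C10.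
- *Forward key step.* (R)-10,11-epoxyfarnesyl acetate A1 is opened by a trivalent titanocene reagent (radical) or by a Lewis acid (cationic). It closes both rings to ent-3β-hydroxyalbicanyl acetate A2.
- *Why turned down.*
  - The termination is not under structural control. The C8 radical or cation loses hydrogen mainly from C17, so the alkene ends up exocyclic and has to be walked into the ring.
  - A1 needs a site-selective and enantioselective oxidation of one of three similar trisubstituted alkenes, which costs several steps.
  - The full C20 chain cannot be used, because C13=C14 sits exactly where it would close a third ring onto C8.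
  - C11 and the side chain must therefore still be added afterwards, and nothing of the end game is saved.

**Alternative 2:** Robinson-annulation logic from (R)-Wieland–Miescher ketone A3.
- *Forward key step.* The proline-type aldol that makes A3. It is followed by ketone differentiation, geminal methylation at C4, reductive setting of the trans fusion and C3 reduction, to reach the hydroxy decalone A4.
- *Why turned down.*
  - The key step sets only C10.
  - All other centres cost separate functional-group steps.
  - A4 still lacks C17 and the C7=C8 bond. Both would have to be built at the hindered C9 ketone before the same homologation as in the present route could even start.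
  - The step count would be roughly twice that of the route chosen.

**Alternative 3:** C9–C11 by allyl transfer from C7.
- *Forward key step.* The cyclic allylboronate A5 (boron on C7, alkene C8=C9) adds to the side-chain aldehyde A6. The same logic holds for a [2,3]- or [3,3]-shift from a C7–O derivative. This would set C9, C11 and the C7=C8 bond at once.
- *Why turned down.*
  - In the half-chair of ring B the pseudoaxial bond at C7 points to the face opposite to C20.
  - A suprafacial transfer therefore delivers C11 axially, anti to C20, which gives the C9-epimeric series.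
  - The correct face would need a boat-like transition state next to the quaternary C10.
  - A6 is a β,γ-unsaturated aldehyde that conjugates readily.
  - A5 is no easier to make than 8.

Key step: step 4

## Route

Step 1
Reactants: 1 (S)-(+)-carvone
Product: 3 (5S,6R)-6-methylcarvone, via lithium dienolate 2 (not isolated)
Conditions: LiN(iPr)2 (LDA), THF, −78 °C; MeI, −78 → 0 °C
Reagents that add atoms: methyl iodide, CI
Why: Kinetic α′-deprotonation of the enone and enolate alkylation bring in C20; the new centre at C10 (mainly methyl trans to isopropenyl) is of no consequence because step 2 flattens it again. The methyl group has to enter first so that the three-carbon arm can enter second, anti to the isopropenyl group.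

Step 2
Reactants: 3 (5S,6R)-6-methylcarvone
Product: 5 (5R,6R)-2,6-dimethyl-5-(prop-1-en-2-yl)-6-(prop-2-yn-1-yl)cyclohex-2-en-1-one, via lithium dienolate 4 (not isolated)
Conditions: LiN(iPr)2, THF/DMPU, −78 → −20 °C; propargyl bromide, −78 → 23 °C
Reagents that add atoms: propargyl bromide, C#CCBr
Why: Enolate alkylation with an activated electrophile builds the quaternary C10. In the tetrasubstituted enolate 4, A(1,2) strain with C20 pushes the isopropenyl group pseudoaxial, so it shields one face and the electrophile enters anti to it. C1 thus ends up trans to C4, the relation a trans-decalin needs; C5 controls C10.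

Step 3
Reactants: 5 (5R,6R)-2,6-dimethyl-5-(prop-1-en-2-yl)-6-(prop-2-yn-1-yl)cyclohex-2-en-1-one
Product: 7 3-[(1R,6R)-1,3-dimethyl-2-oxo-6-(prop-1-en-2-yl)cyclohex-3-en-1-yl]propanal, via alkenylboronate 6 (not isolated)
Conditions: pinacolborane, Cp2ZrHCl (10 mol %), Et3N (10 mol %), CH2Cl2, 23 °C; then NaBO3·4H2O, THF/H2O, 23 °C
Reagents that add atoms: sodium perborate, [Na+].[O-]OB=O
Why: Zirconium-catalysed syn-hydroboration puts boron on the terminal alkyne carbon C3, and mild oxidation gives the enol and then the aldehyde, an overall anti-Markovnikov hydration. The terminal alkyne reacts far faster than the hindered 1,1-disubstituted alkene or the flanked enone, and perborate avoids nucleophilic epoxidation of the enone.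

Step 4
Reactants: 7 3-[(1R,6R)-1,3-dimethyl-2-oxo-6-(prop-1-en-2-yl)cyclohex-3-en-1-yl]propanal
Product: 8 ent-3β-hydroxy-11-nordrim-7-en-9-one (trans-decalin with equatorial 3-OH)
Conditions: Fe(acac)3 (0.3 equiv), PhSiH3 (slow addition), EtOH (0.02 M), 60 °C, Ar
Reagents that add atoms: none
Why: The iron hydride formed from Fe(acac)3 and PhSiH3 transfers a hydrogen atom to the terminal CH2 of the isopropenyl group, which makes the second methyl on C4 and leaves a nucleophilic tertiary radical at C4. This radical adds to the aldehyde carbon C3 in a 6-exo-trig closure (C3–C4 bond, ring A), and the alkoxy radical is reduced by divalent iron and protonated by EtOH, which pulls the reversible addition forward and returns trivalent iron. The closest known reaction types are the hydrogen-atom-transfer-initiated reductive cyclisation of alkene-tethered ketones and the iron-catalysed addition of unactivated alkenes to aldehydes. The ring fusion is not made here but read out: C4 on C5 and C1 on C10 are trans-diequatorial on ring B, so only a chair-like transition state leading to the trans-decalin is within reach. C3 is the one new stereocentre; the carbonyl oxygen should sit pseudoequatorial to avoid the axial H1 and H5, and because the addition is reversible the more stable and more exposed equatorial alkoxy radical should be the one that is trapped. The step needs chemoselective hydrogen-atom transfer to the electron-neutral 1,1-disubstituted alkene, and the only other alkene, C7=C8, is trisubstituted and electron-poor. Neither C7 nor C9 can be reached by the C4 radical except through a four-membered ring, so the aldehyde is the only acceptor, and high dilution suppresses intermolecular coupling.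

Step 5
Reactants: 8 ent-3β-hydroxy-11-nordrim-7-en-9-one
Product: 9 ent-3β-hydroxy-9,11-epoxydrim-7-ene (spiro-epoxide with C11 axial and anti to C20)
Conditions: Me3SI (3.5 equiv), n-BuLi (3.3 equiv), THF, −10 °C; then 8, −10 → 23 °C
Reagents that add atoms: trimethylsulfonium iodide, C[S+](C)C.[I-]
Why: Corey–Chaykovsky epoxidation; the small, unstabilised sulfonium methylide adds 1,2 to enones and tolerates flanked ketones. It attacks C9 axially, on the face anti to the axial C20, so C11 becomes axial and oxygen equatorial. The free 3-OH only consumes one extra equivalent of ylide.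

Step 6
Reactants: 9 ent-3β-hydroxy-9,11-epoxydrim-7-ene
Product: 10 ent-3β-acetoxy-9,11-epoxydrim-7-ene
Conditions: Ac2O, pyridine, DMAP (cat.), CH2Cl2, 23 °C
Reagents that add atoms: acetic anhydride, CC(=O)OC(C)=O
Why: Standard acylation of the only hydroxyl group; the vinyl epoxide is stable to these basic conditions. The acetate is placed here because it would not survive step 5 and because all later steps tolerate it.

Step 7
Reactants: 10 ent-3β-acetoxy-9,11-epoxydrim-7-ene
Product: 11 ent-3β-acetoxydrim-7-en-11-al
Conditions: BF3·OEt2 (0.2 equiv), CH2Cl2, −78 °C, short contact; Et3N quench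
Reagents that add atoms: none
Why: Meinwald rearrangement; the C9–O bond ionises because C9 is tertiary and allylic, and a hydride moves from C11 to C9. By least motion it enters the lobe opposite to the departing oxygen, so H9 becomes axial (anti to C20) and the formyl group equatorial, which is also the more stable epimer. Low temperature and a basic quench keep the C7=C8 bond out of conjugation.

Step 8
Reactants: 11 ent-3β-acetoxydrim-7-en-11-al; 12 isoprene; 13 (−)-B-methoxydiisopinocampheylborane
Product: 17 (11S)-ent-3β-acetoxylabda-7,13(16),14-trien-11-ol, via isoprenylpotassium 14 (not isolated), via isoprenylborane 15 (not isolated), via borinate 16 (not isolated)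
Conditions: 12, n-BuLi, KOt-Bu, 2,2,6,6-tetramethylpiperidine, THF, −78 °C; 13; BF3·OEt2, −78 °C; then 11, −78 → −40 °C; NaBO3·4H2O, THF/H2O, 23 °C
Reagents that add atoms: none
Why: Brown allylboration with the 2-vinylallyl (isoprenyl) borane forms C11–C12 through a closed Zimmerman–Traxler chair at the γ-CH2 of a symmetrical allyl unit, so no regiochemical question arises. The isopinocampheyl groups derived from (+)-α-pinene direct attack to the Si face of α-branched aldehydes, which corresponds to 11S here (C9 ranks above C12). The dialkylborane reacts with hindered aldehydes at low temperature and leaves the acetate untouched.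

Step 9
Reactants: 17 (11S)-ent-3β-acetoxylabda-7,13(16),14-trien-11-ol
Product: 19 (11S,13E)-ent-3β-acetoxylabda-7,13-diene-11,15-diol, via bis-boryl compound 18 (not isolated)
Conditions: pinacolborane (2.5 equiv), FeCl2[2-(2,6-iPr2C6H3N=CH)C5H4N] (5 mol %), Mg (10 mol %), Et2O, 23 °C; then NaBO3·4H2O, THF/H2O, 23 °C
Reagents that add atoms: sodium perborate, [Na+].[O-]OB=O
Why: Iron-catalysed 1,4-hydroboration of a 2-substituted 1,3-diene, as known for myrcene-type dienes, followed by oxidation of the allylboronate. The first equivalent of borane masks the 11-OH as a borate. The diene binds s-cis, so C16 (which receives H) and C15 (which receives B) end up cis on the new C13=C14 bond, which is the 13E geometry; the trisubstituted C7=C8 bond is not a diene and stays inert.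

Step 10
Reactants: 19 (11S,13E)-ent-3β-acetoxylabda-7,13-diene-11,15-diol
Product: 20 (3R,5S,9R,10R,11S,13E)-labda-7,13-diene-3,11,15-triol 3,15-diacetate (target)
Conditions: Ac2O (1.1 equiv), pyridine, CH2Cl2, 0 °C
Reagents that add atoms: acetic anhydride, CC(=O)OC(C)=O
Why: Selective acylation; the primary allylic 15-OH should react far faster than the secondary 11-OH, which is buried between C1H2, C17 and C20. No catalyst is added, so that the hindered alcohol is left alone.

## Compound list

1 | (S)-(+)-carvone | CC1=CC[C@@H](CC1=O)C(C)=C | starting material
2 | lithium cross-conjugated dienolate of 1 | CC1=CC[C@@H](C=C1[O-])C(C)=C.[Li+] | intermediate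
3 | (5S,6R)-6-methylcarvone | CC1=CC[C@H](C(C)=C)[C@@H](C)C1=O | intermediate
4 | lithium dienolate of 3 | CC1=CC[C@H](C(C)=C)C(C)=C1[O-].[Li+] | intermediate
5 | (5R,6R)-2,6-dimethyl-5-(prop-1-en-2-yl)-6-(prop-2-yn-1-yl)cyclohex-2-en-1-one | CC1=CC[C@H](C(C)=C)[C@@](C)(CC#C)C1=O | intermediate
6 | (E)-alkenyl pinacol boronate of 5 | CC1=CC[C@H](C(C)=C)[C@@](C)(C/C=C/B2OC(C)(C)C(C)(C)O2)C1=O | intermediate
7 | 3-[(1R,6R)-1,3-dimethyl-2-oxo-6-(prop-1-en-2-yl)cyclohex-3-en-1-yl]propanal | CC1=CC[C@H](C(C)=C)[C@@](C)(CCC=O)C1=O | intermediate
8 | ent-3β-hydroxy-11-nordrim-7-en-9-one | O=C1C(C)=CC[C@@H]2C(C)(C)[C@H](O)CC[C@]21C | intermediate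
9 | ent-3β-hydroxy-9,11-epoxydrim-7-ene (C11 axial) | C1O[C@@]12C(C)=CC[C@@H]3C(C)(C)[C@H](O)CC[C@@]23C | intermediate
10 | ent-3β-acetoxy-9,11-epoxydrim-7-ene | C1O[C@@]12C(C)=CC[C@@H]3C(C)(C)[C@H](OC(C)=O)CC[C@@]23C | intermediate
11 | ent-3β-acetoxydrim-7-en-11-al | O=C[C@@H]1C(C)=CC[C@@H]2C(C)(C)[C@H](OC(C)=O)CC[C@]21C | intermediate
12 | isoprene | C=CC(C)=C | starting material
13 | (−)-B-methoxydiisopinocampheylborane | COB([C@@H]1C[C@@H]2C[C@H]([C@H]1C)C2(C)C)[C@@H]1C[C@@H]2C[C@H]([C@H]1C)C2(C)C | starting material
14 | isoprenylpotassium (2-vinylallylpotassium) | [K+].[CH2-]C(=C)C=C | intermediate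
15 | B-(2-methylenebut-3-enyl)diisopinocampheylborane | C=CC(=C)CB([C@@H]1C[C@@H]2C[C@H]([C@H]1C)C2(C)C)[C@@H]1C[C@@H]2C[C@H]([C@H]1C)C2(C)C | intermediate
16 | diisopinocampheylborinate of 17 | C=CC(=C)C[C@H](OB([C@@H]1C[C@@H]2C[C@H]([C@H]1C)C2(C)C)[C@@H]1C[C@@H]2C[C@H]([C@H]1C)C2(C)C)[C@@H]1C(C)=CC[C@@H]2C(C)(C)[C@H](OC(C)=O)CC[C@]21C | intermediate
17 | (11S)-ent-3β-acetoxylabda-7,13(16),14-trien-11-ol | C=CC(=C)C[C@H](O)[C@@H]1C(C)=CC[C@@H]2C(C)(C)[C@H](OC(C)=O)CC[C@]21C | intermediate
18 | 11-O-boryl (13E)-15-allylboronate | CC1(C)OB(C/C=C(\C)C[C@H](OB2OC(C)(C)C(C)(C)O2)[C@@H]2C(C)=CC[C@@H]3C(C)(C)[C@H](OC(C)=O)CC[C@]32C)OC1(C)C | intermediate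
19 | (11S,13E)-ent-3β-acetoxylabda-7,13-diene-11,15-diol | OC/C=C(\C)C[C@H](O)[C@@H]1C(C)=CC[C@@H]2C(C)(C)[C@H](OC(C)=O)CC[C@]21C | intermediate
20 | (3R,5S,9R,10R,11S,13E)-labda-7,13-diene-3,11,15-triol 3,15-diacetate | CC(=O)OC/C=C(\C)C[C@H](O)[C@@H]1C(C)=CC[C@@H]2C(C)(C)[C@H](OC(C)=O)CC[C@]21C | target

## Step count

Total step count: 10. Longest linear sequence: 10 steps from 1. Compounds 12 and 13 are bought and enter in step 8.

## Steps that are least certain to work

**Step 4 (key step).**
- *What may go wrong.*
  - Addition of a tertiary radical to C=O is reversible, and β-scission gives the tertiary radical back. The most likely failure is quenching of the C4 radical by a second hydrogen-atom transfer, which amounts to net hydrogenation of the isopropenyl group.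
  - Incomplete facial selectivity at C3 and direct silane reduction of the aldehyde are secondary risks.
- *Fallback.* It sets out from 7 and changes both the acceptor and the way C3 is set.
  - The aldehyde is converted with I2 and aqueous NH3 into the keto nitrile F1.
  - F1 is cyclised by the known hydrogen-atom-transfer-mediated closure of alkenyl nitriles (Fe(acac)3, PhSiH3). This gives the cyclic imine F2, whose iminyl precursor does not fragment back as readily.
  - Hydrolysis on work-up gives the 3,9-dione F3.
  - NaBH4 in MeOH at low temperature reduces the saturated C3 ketone by axial hydride attack in preference to the flanked enone, and the route is rejoined at 8.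
  - A C3-epimeric mixture from step 4 could also be oxidised to F3 and corrected in the same way.

**Step 5.**
- *What may go wrong.* The C9 ketone lies between the quaternary C10 and C8 with its methyl group, so slow addition and competing γ-deprotonation at C6 by the basic ylide are the likely problems.
- *Fallback.* It sets out from 8 and sets H9 by hydroboration instead of a hydride shift.
  - Me3SiCH2Li/CeCl3 adds to give the β-hydroxysilane F4.
  - KH induces the Peterson olefination to the exocyclic dienol F5.
  - Acetylation gives the diene acetate F6.
  - 9-BBN adds to the terminal C9=C11 bond from the face anti to C20 to give the B-alkylborane F7.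
  - F7 is oxidised directly with pyridinium chlorochromate, [C5H5NH][CrO3Cl], to 11.

**Step 7.**
- *What may go wrong.* The allylic cation can lose a proton instead of accepting the hydride, and the product can drift into the conjugated C8=C9 aldehyde or epimerise at C9 while the Lewis acid is present.
- *Fallback.* It sets out from 10 and avoids cationic conditions.
  - Hydrogenolysis of the alkenyl oxirane with formate under zerovalent palladium (Pd2(dba)3·CHCl3, PBu3, HCO2H/Et3N, dioxane) delivers hydride to C9 with inversion. This gives the homoallylic alcohol F8.
  - Dess–Martin periodinane oxidises F8 to 11.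

**Step 8.**
- *What may go wrong.* The aldehyde is chiral and crowded. Erosion of the reagent-controlled facial selectivity in a mismatched pairing, or sluggish addition, is the main risk.
- *Fallback.* It sets out from 11 and sets C11 by hydride instead of carbon delivery.
  - An indium-mediated Barbier reaction with 2-(bromomethyl)buta-1,3-diene gives 17 together with its C11 epimer F9.
  - Buffered Dess–Martin oxidation of the mixture gives the ketone F10.
  - Corey–Bakshi–Shibata reduction with the (R)-methyl oxazaborolidine and catecholborane at −78 °C gives 17.
  - In this reduction the reagent and the Felkin–Anh preference (hydride anti to C10) should point the same way.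

**Step 9.**
- *What may go wrong.* Boron may be delivered to C16 instead of C15, or the low-valent iron catalyst may be deactivated by the borate and ester groups.
- *Fallback.* It sets out from 11 and builds the alkene by metathesis.
  - Compound 13 and methallylmagnesium chloride give the methallylborane F11.
  - F11 adds to 11 with the same facial sense to give the methallyl carbinol F12.
  - Cross-metathesis of F12 with (Z)-but-2-ene-1,4-diyl diacetate and the second-generation Hoveyda–Grubbs catalyst gives 20 directly.
  - The price is a less selective alkene geometry, so the isomers would have to be separated.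

## Further compounds

F1 | step 4 | 3-[(1R,6R)-1,3-dimethyl-2-oxo-6-(prop-1-en-2-yl)cyclohex-3-en-1-yl]propanenitrile | CC1=CC[C@H](C(C)=C)[C@@](C)(CCC#N)C1=O
F2 | step 4 | 3-imino-11-nordrim-7-en-9-one (ent series) | O=C1C(C)=CC[C@@H]2C(C)(C)C(=N)CC[C@]21C
F3 | step 4 | ent-11-nordrim-7-ene-3,9-dione | O=C1C(C)=CC[C@@H]2C(C)(C)C(=O)CC[C@]21C
F4 | step 5 | 9-(trimethylsilylmethyl) carbinol of 8 (CH2Si axial) | C[Si](C)(C)C[C@@]1(O)C(C)=CC[C@@H]2C(C)(C)[C@H](O)CC[C@]21C
F5 | step 5 | ent-drima-7,9(11)-dien-3β-ol | C=C1C(C)=CC[C@@H]2C(C)(C)[C@H](O)CC[C@]21C
F6 | step 5 | ent-3β-acetoxydrima-7,9(11)-diene | C=C1C(C)=CC[C@@H]2C(C)(C)[C@H](OC(C)=O)CC[C@]21C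
F7 | step 5 | B-(ent-3β-acetoxydrim-7-en-11-yl)-9-borabicyclo[3.3.1]nonane | C(B1C2CCCC1CCC2)[C@@H]1C(C)=CC[C@@H]2C(C)(C)[C@H](OC(C)=O)CC[C@]21C
F8 | step 7 | ent-3β-acetoxydrim-7-en-11-ol | OC[C@@H]1C(C)=CC[C@@H]2C(C)(C)[C@H](OC(C)=O)CC[C@]21C
F9 | step 8 | (11R)-epimer of 17 | C=CC(=C)C[C@@H](O)[C@@H]1C(C)=CC[C@@H]2C(C)(C)[C@H](OC(C)=O)CC[C@]21C
F10 | step 8 | ent-3β-acetoxylabda-7,13(16),14-trien-11-one | C=CC(=C)CC(=O)[C@@H]1C(C)=CC[C@@H]2C(C)(C)[C@H](OC(C)=O)CC[C@]21C
F11 | step 9 | B-methallyldiisopinocampheylborane | CC(=C)CB([C@@H]1C[C@@H]2C[C@H]([C@H]1C)C2(C)C)[C@@H]1C[C@@H]2C[C@H]([C@H]1C)C2(C)C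
F12 | step 9 | (11S)-methallyl carbinol of 11 | CC(=C)C[C@H](O)[C@@H]1C(C)=CC[C@@H]2C(C)(C)[C@H](OC(C)=O)CC[C@]21C
A1 | alternative 1 | (R)-10,11-epoxyfarnesyl acetate | CC(=O)OC/C=C(\C)CC/C=C(\C)CC[C@H]1OC1(C)C
A2 | alternative 1 | ent-3β-hydroxyalbicanyl acetate | CC(=O)OC[C@@H]1C(=C)CC[C@@H]2C(C)(C)[C@H](O)CC[C@]21C
A3 | alternative 2 | (R)-Wieland–Miescher ketone | O=C1CCCC2=CC(=O)CC[C@]21C
A4 | alternative 2 | ent-3β-hydroxy-4,4,10-trimethyl-trans-decal-9-one | O=C1CCC[C@@H]2C(C)(C)[C@H](O)CC[C@]21C
A5 | alternative 3 | ent-3β-acetoxy-7-(pinacolboryl)-11-nordrim-8-ene (boron pseudoaxial) | C1=C(C)[C@@H](B3OC(C)(C)C(C)(C)O3)C[C@@H]2C(C)(C)[C@H](OC(C)=O)CC[C@]21C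
A6 | alternative 3 | (E)-3-methyl-5-oxopent-2-enyl acetate | CC(=O)OC/C=C(\C)CC=O
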